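At every moment the unused part of the Q charge and the used part make up the whole charge, and we take it that a used Q begins at most one chain. So if f is the part of the charge that has begun chains and n is the units in chains per Q charged, the average chain holds n/f units.

| flask | Z | Q | remark | time |
|---|---|---|---|---|
| Wednesday's | 0.091 M | 3.2 mM | run made earlier |  |
| Monday's | 0.091 M | 5.1 mM | run made earlier |  |
| Sunday's | 0.045 M | 2.3 mM | run made earlier |  |
| flask | 0.091 M | 2.3 mM |  | 8.0 min |

| run | time / min | X / % | Z / % |
|---|---|---|---|
| Wednesday's | 0.833 | 4.8 | 96.0 |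
| Wednesday's | 1.33 | 10.1 | 89.5 |
| Wednesday's | 2.50 | 28.4 | 71.3 |
| Wednesday's | 5.00 | 67.4 | 32.5 |
| Wednesday's | 10.0 | 94.5 | 3.9 |
| Monday's | 0.833 | 7.0 | 93.6 |
| Monday's | 1.33 | 15.5 | 84.6 |
| Monday's | 2.50 | 41.1 | 59.2 |
| Monday's | 5.00 | 81.4 | 18.9 |
| Monday's | 10.0 | 97.4 | 1.8 |
| Sunday's | 0.833 | 1.8 | 98.5 |
| Sunday's | 2.50 | 12.9 | 88.6 |
| Sunday's | 4.00 | 26.8 | 71.5 |
| Sunday's | 6.00 | 47.7 | 52.0 |
| Sunday's | 10.0 | 77.2 | 22.2 |

(scatter of a reading: 0.5 percentage points)

- the average divides the monomer in chains by the number of chains begun, living and dead together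
- the numbers in the tables scatter by 0.5 percentage points (one standard deviation)
- the earlier runs do not show the number of chains; that part of a forecast is a guess

* average number of monomer units in a chain (chains begun, living or dead) at 8.0 min
* part of the Z that has reacted at 8.0 min

We first need the reacted part of Z, using s, the logarithm of charge over Z left. In Wednesday's run s is 1.12 at 5.00 min and 3.24 at 10.0 min, so a straight line gives 2.40 at 8.0 min. Monday's run, with 1.59 times the Q, shows 1.48 times that s at 5.00 min, which makes s go as Q to the power 0.844. Carried to the asked flask's 2.3 mM, s is 1.81, so we expect 83.7% reacted.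

Then n comes to 33.1, the reacted part times the ratio of the Z charge to the Q charge. Guessing f at 0.5, we commit to 66.2 units.

That guess is the weak link. We read the late slope of s as following the chains: from 5.00 min to 10.0 min it is 0.424 min⁻¹ on Wednesday and 0.470 min⁻¹ on Monday. Monday's f then reads 0.696 of Wednesday's, a reading that rests on small Z readings with their scatter, so we hold our guess loosely. Since f is at most one by the opening balance, our estimate of the asked flask's chain length cannot go below 33.1 units.

The forecast gives 60 units and 83%: “About half the Q has started chains”. Its chain length lies below ours.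

The flask gives 118 units and 82.4%.

    Z + L → X + L, rate k1*[L]*[Z] (k = 8.41 L mol⁻¹ s⁻¹)
    Z + Q → L + X (k = 0.0140 L mol⁻¹ s⁻¹)
    Z + Q → E (k = 0.00740 L mol⁻¹ s⁻¹)

In the flask, n is 32.6, so f is 0.276, less than our guess. Q left in the flask is 58% of its charge, so the 14.4% of the charge neither left nor in chains stands in E. The neighbouring flask, the same but with 0.23 M of Z, reacts 94.8% at the same time, so its n is 94.8. Its chains hold 229 units, which makes its f 0.414, with 37% of its Q left.

All runs were computed for substances that don't exist; scatter was added.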